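**Retrosynthetic overview**
1. The tiglate (C8–O) and the 4‑hydroxybenzoate (C4–O) are put on last; the C8 carbinol comes from catalyst‑controlled reduction of a cis‑fused hydroazulenone.
2. The enone comes from a Nef reaction and conjugation of a nitro‑cycloheptene, which is closed by ring‑closing metathesis (seven‑membered ring, formed second).
3. The C4 carbinol comes from chelation‑controlled vinyl addition to a cyclopentanecarbaldehyde.
4. The cyclopentane (five‑membered ring, formed first; three stereocentres including the quaternary carbon) comes from one aminocatalytic nitro‑Michael/aldol domino between an achiral keto‑enal and an achiral nitroalkene.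
5. The keto‑enal comes from isobutyraldehyde and methyl vinyl ketone (Stetter reaction, then formylolefination).

Assumption: the SMILES is read as the cis‑fused (3R,3aS,4S,8S,8aR)‑octahydroazulene carrying an (E)‑2‑methylbut‑2‑enoate (tiglate); locants in the text are those of each compound's own name.

**Step 1**
Reactants: 1 2‑methylpropanal (isobutyraldehyde); 2 but‑3‑en‑2‑one (methyl vinyl ketone)
Product: 3 6‑methylheptane‑2,5‑dione
Conditions: 3‑benzyl‑5‑(2‑hydroxyethyl)‑4‑methylthiazolium chloride (10 mol %), Et3N (0.5 equiv), EtOH, 80 °C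
Reagents that add atoms: none
Why: Stetter reaction – the thiazolylidene turns the aldehyde into an acyl anion equivalent (Breslow intermediate) that adds 1,4 to the unhindered vinyl ketone; no stereocentre is formed.

**Step 2**
Reactants: 3 6‑methylheptane‑2,5‑dione; 4 diethyl [(E)‑2‑(cyclohexylamino)ethenyl]phosphonate
Product: 6 (2E)‑3,7‑dimethyl‑6‑oxooct‑2‑enal, via unsaturated aldimine 5 (not isolated)
Conditions: NaH, THF, 0 → 23 °C; then (CO2H)2, H2O/toluene, 23 °C; E isomer separated by chromatography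
Reagents that add atoms: water, O
Why: Nagata formylolefination (Horner–Wadsworth–Emmons reaction of a metallated enamine phosphonate, then imine hydrolysis); the methyl ketone reacts before the hindered isopropyl ketone and no stereocentre is formed.

**Step 3**
Reactants: 7 4‑bromo‑2‑methylbut‑1‑ene
Product: 8 2‑methyl‑4‑nitrobut‑1‑ene
Conditions: NaNO2, phloroglucinol, DMF, 23 °C
Reagents that add atoms: sodium nitrite, [Na+].[O-]N=O
Why: Kornblum reaction – SN2 displacement of the unhindered primary bromide by nitrite through nitrogen; no stereocentre is formed.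

**Step 4**
Reactants: 6 (2E)‑3,7‑dimethyl‑6‑oxooct‑2‑enal; 8 2‑methyl‑4‑nitrobut‑1‑ene
Product: 10 (1R,2R,5R)‑2‑hydroxy‑5‑methyl‑5‑(3‑methyl‑1‑nitrobut‑3‑en‑1‑yl)‑2‑(propan‑2‑yl)cyclopentane‑1‑carbaldehyde, via open‑chain Michael adduct 9 (not isolated)
Conditions: (S)‑α,α‑diphenylprolinol trimethylsilyl ether (20 mol %), PhCO2H (20 mol %), 8 (2 equiv), iPrOH, 23 °C, 72 h
Reagents that add atoms: none
Why: Proposed new method: an iminium–enamine relay in which the nitronate of 8 adds to the β,β‑disubstituted E‑iminium of 6 from the face away from the CPh2OSiMe3 group (quaternary ring C5 set as R), and the catalyst‑bound enamine then attacks the tethered isopropyl ketone through the same open face in a 5‑enolexo aldol (CHO cis to the nitroalkyl arm; OH cis to CHO because the ketone oxygen sits next to the iminium and the isopropyl group turns away); the closest known reactions are diphenylprolinol silyl ether nitroalkane additions to β,β‑disubstituted enals and aminocatalytic Michael/aldol cyclopentane annulations, which have not been joined for a quaternary centre with closure onto an unactivated dialkyl ketone; a Michael/Henry shunt is disfavoured because the nitronate carbon is secondary and neopentyl, and the nitro carbon is formed as both epimers, which is harmless.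

**Step 5**
Reactants: 10 (1R,2R,5R)‑2‑hydroxy‑5‑methyl‑5‑(3‑methyl‑1‑nitrobut‑3‑en‑1‑yl)‑2‑(propan‑2‑yl)cyclopentane‑1‑carbaldehyde; 11 vinylmagnesium bromide (CH2=CHMgBr)
Product: 12 (1S)‑1‑[(1S,2R,5R)‑2‑hydroxy‑5‑methyl‑5‑(3‑methyl‑1‑nitrobut‑3‑en‑1‑yl)‑2‑(propan‑2‑yl)cyclopentyl]prop‑2‑en‑1‑ol
Conditions: 11 (3.5 equiv), THF, −78 → −30 °C; aq. NH4Cl, 0 °C
Reagents that add atoms: none
Why: Cram‑chelate (chelation‑controlled) Grignard addition – the first equivalents make the magnesium alkoxide of the tertiary alcohol and an inert nitronate, the alkoxide chelates the cis aldehyde, and vinyl attacks the face turned away from the quaternary ring carbon, giving the (1S) carbinol.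

**Step 6**
Reactants: 12 (1S)‑1‑[(1S,2R,5R)‑2‑hydroxy‑5‑methyl‑5‑(3‑methyl‑1‑nitrobut‑3‑en‑1‑yl)‑2‑(propan‑2‑yl)cyclopentyl]prop‑2‑en‑1‑ol
Product: 13 (3R,3aS,4S,8aR)‑6,8a‑dimethyl‑8‑nitro‑3‑(propan‑2‑yl)‑1,2,3,3a,4,7,8,8a‑octahydroazulene‑3,4‑diol
Conditions: second‑generation Grubbs catalyst RuCl2(=CHPh)(H2IMes)(PCy3) (5 mol %), CH2Cl2 (0.005 M), 40 °C
Reagents that add atoms: none
Why: Ring‑closing metathesis – the two alkenyl arms are cis on the cyclopentane, the vinyl carbinol initiates and closes onto the 1,1‑disubstituted alkene to give the cis‑fused cycloheptene; no stereocentre changes.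

**Step 7**
Reactants: 13 (3R,3aS,4S,8aR)‑6,8a‑dimethyl‑8‑nitro‑3‑(propan‑2‑yl)‑1,2,3,3a,4,7,8,8a‑octahydroazulene‑3,4‑diol
Product: 16 (3R,3aS,4S,8aR)‑3,4‑dihydroxy‑6,8a‑dimethyl‑3‑(propan‑2‑yl)‑1,2,3,3a,4,5‑hexahydroazulen‑8(8aH)‑one, via sodium nitronate 14 (not isolated), via deconjugated enone 15 (not isolated)
Conditions: NaOMe, MeOH, 0 °C; then TiCl3, NH4OAc, H2O/THF (pH 5–6), 0 → 23 °C; then DBU (0.2 equiv), CH2Cl2, 23 °C
Reagents that add atoms: water, O
Why: McMurry–Melton reductive Nef reaction – TiCl3 reduces the nitronate to the imine, which hydrolyses to the ketone under buffered conditions that spare the tertiary and allylic alcohols; DBU then moves the ring alkene into conjugation (base‑mediated enone isomerization), and the stereorandom nitro carbon disappears.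

**Step 8**
Reactants: 16 (3R,3aS,4S,8aR)‑3,4‑dihydroxy‑6,8a‑dimethyl‑3‑(propan‑2‑yl)‑1,2,3,3a,4,5‑hexahydroazulen‑8(8aH)‑one; 17 4‑(acetyloxy)benzoyl chloride
Product: 18 (3R,3aS,4S,8aR)‑3‑hydroxy‑6,8a‑dimethyl‑8‑oxo‑3‑(propan‑2‑yl)‑1,2,3,3a,4,5,8,8a‑octahydroazulen‑4‑yl 4‑(acetyloxy)benzoate
Conditions: Et3N, DMAP (10 mol %), CH2Cl2, 0 → 23 °C
Reagents that add atoms: none
Why: DMAP‑catalysed acylation (nucleophilic acyl‑transfer catalysis) – only the secondary C4 hydroxyl reacts, the tertiary C3 hydroxyl is inert, and no stereocentre is touched.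

**Step 9**
Reactants: 18 (3R,3aS,4S,8aR)‑3‑hydroxy‑6,8a‑dimethyl‑8‑oxo‑3‑(propan‑2‑yl)‑1,2,3,3a,4,5,8,8a‑octahydroazulen‑4‑yl 4‑(acetyloxy)benzoate
Product: 19 (3R,3aS,4S,8S,8aR)‑3,8‑dihydroxy‑6,8a‑dimethyl‑3‑(propan‑2‑yl)‑1,2,3,3a,4,5,8,8a‑octahydroazulen‑4‑yl 4‑(acetyloxy)benzoate
Conditions: (R)‑2‑methyl‑CBS‑oxazaborolidine (0.5 equiv), catecholborane (2.5 equiv), toluene, −78 °C; then MeOH, pH 7 buffer
Reagents that add atoms: none
Why: Corey–Bakshi–Shibata reduction – 1,2‑hydride delivery to the enone under catalyst control, with the fully substituted C8a side taken as the large group so that the (R)‑oxazaborolidine sets C8 as S; the esters survive at −78 °C.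

**Step 10**
Reactants: 19 (3R,3aS,4S,8S,8aR)‑3,8‑dihydroxy‑6,8a‑dimethyl‑3‑(propan‑2‑yl)‑1,2,3,3a,4,5,8,8a‑octahydroazulen‑4‑yl 4‑(acetyloxy)benzoate; 20 (2E)‑2‑methylbut‑2‑enoyl chloride (tigloyl chloride)
Product: 21 (3R,3aS,4S,8S,8aR)‑4‑{[4‑(acetyloxy)benzoyl]oxy}‑3‑hydroxy‑6,8a‑dimethyl‑3‑(propan‑2‑yl)‑1,2,3,3a,4,5,8,8a‑octahydroazulen‑8‑yl (2E)‑2‑methylbut‑2‑enoate
Conditions: Et3N, DMAP (1 equiv), CH2Cl2, 0 → 40 °C
Reagents that add atoms: none
Why: DMAP‑catalysed acylation of the hindered allylic C8 alcohol with retention; the tertiary alcohol does not react and the E‑configured acyl group does not isomerize.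

**Step 11**
Reactants: 21 (3R,3aS,4S,8S,8aR)‑4‑{[4‑(acetyloxy)benzoyl]oxy}‑3‑hydroxy‑6,8a‑dimethyl‑3‑(propan‑2‑yl)‑1,2,3,3a,4,5,8,8a‑octahydroazulen‑8‑yl (2E)‑2‑methylbut‑2‑enoate
Product: 22 (3R,3aS,4S,8S,8aR)‑3‑hydroxy‑4‑[(4‑hydroxybenzoyl)oxy]‑6,8a‑dimethyl‑3‑(propan‑2‑yl)‑1,2,3,3a,4,5,8,8a‑octahydroazulen‑8‑yl (2E)‑2‑methylbut‑2‑enoate
Conditions: K2CO3 (0.2 equiv), MeOH, 0 °C, 30 min
Reagents that add atoms: none
Why: Base‑catalysed transesterification (Zemplén‑type methanolysis) – the phenyl acetate is far more electrophilic than the two alkyl esters, and the phenoxide formed deactivates the benzoate further.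

**Compound list**
1 | 2‑methylpropanal | CC(C)C=O | starting material
2 | but‑3‑en‑2‑one | CC(=O)C=C | starting material
3 | 6‑methylheptane‑2,5‑dione | CC(=O)CCC(=O)C(C)C | intermediate
4 | diethyl [(E)‑2‑(cyclohexylamino)ethenyl]phosphonate | CCOP(=O)(OCC)/C=C/NC1CCCCC1 | starting material
5 | (6E)‑8‑(cyclohexylimino)‑2,6‑dimethyloct‑6‑en‑3‑one | CC(C)C(=O)CC/C(C)=C/C=NC1CCCCC1 | intermediate
6 | (2E)‑3,7‑dimethyl‑6‑oxooct‑2‑enal | CC(C)C(=O)CC/C(C)=C/C=O | intermediate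
7 | 4‑bromo‑2‑methylbut‑1‑ene | C=C(C)CCBr | starting material
8 | 2‑methyl‑4‑nitrobut‑1‑ene | C=C(C)CC[N+](=O)[O-] | intermediate
9 | (3R)‑3,7‑dimethyl‑3‑(3‑methyl‑1‑nitrobut‑3‑en‑1‑yl)‑6‑oxooctanal (nitro carbon epimers) | O=CC[C@](C)(C(CC(C)=C)[N+](=O)[O-])CCC(=O)C(C)C | intermediate
10 | (1R,2R,5R)‑2‑hydroxy‑5‑methyl‑5‑(3‑methyl‑1‑nitrobut‑3‑en‑1‑yl)‑2‑(propan‑2‑yl)cyclopentane‑1‑carbaldehyde (nitro carbon epimers) | O=C[C@@H]1[C@](C)(C(CC(C)=C)[N+](=O)[O-])CC[C@@]1(O)C(C)C | intermediate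
11 | vinylmagnesium bromide | C=C[Mg]Br | starting material
12 | (1S)‑1‑[(1S,2R,5R)‑2‑hydroxy‑5‑methyl‑5‑(3‑methyl‑1‑nitrobut‑3‑en‑1‑yl)‑2‑(propan‑2‑yl)cyclopentyl]prop‑2‑en‑1‑ol | C=C[C@H](O)[C@@H]1[C@](C)(C(CC(C)=C)[N+](=O)[O-])CC[C@@]1(O)C(C)C | intermediate
13 | (3R,3aS,4S,8aR)‑6,8a‑dimethyl‑8‑nitro‑3‑(propan‑2‑yl)‑1,2,3,3a,4,7,8,8a‑octahydroazulene‑3,4‑diol (C8 epimers) | [O-][N+](=O)C1CC(C)=C[C@H](O)[C@@H]2[C@@]1(C)CC[C@@]2(O)C(C)C | intermediate
14 | sodium nitronate (aci‑nitro salt) of 13 | [Na+].[O-][N+]([O-])=C1CC(C)=C[C@H](O)[C@@H]2[C@@]1(C)CC[C@@]2(O)C(C)C | intermediate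
15 | (3R,3aS,4S,8aR)‑3,4‑dihydroxy‑6,8a‑dimethyl‑3‑(propan‑2‑yl)‑1,2,3,3a,4,7‑hexahydroazulen‑8(8aH)‑one | O=C1CC(C)=C[C@H](O)[C@@H]2[C@@]1(C)CC[C@@]2(O)C(C)C | intermediate
16 | (3R,3aS,4S,8aR)‑3,4‑dihydroxy‑6,8a‑dimethyl‑3‑(propan‑2‑yl)‑1,2,3,3a,4,5‑hexahydroazulen‑8(8aH)‑one | O=C1C=C(C)C[C@H](O)[C@@H]2[C@@]1(C)CC[C@@]2(O)C(C)C | intermediate
17 | 4‑(acetyloxy)benzoyl chloride | CC(=O)Oc1ccc(cc1)C(Cl)=O | starting material
18 | (3R,3aS,4S,8aR)‑3‑hydroxy‑6,8a‑dimethyl‑8‑oxo‑3‑(propan‑2‑yl)‑1,2,3,3a,4,5,8,8a‑octahydroazulen‑4‑yl 4‑(acetyloxy)benzoate | O=C1C=C(C)C[C@H](OC(=O)c2ccc(OC(C)=O)cc2)[C@@H]2[C@@]1(C)CC[C@@]2(O)C(C)C | intermediate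
19 | (3R,3aS,4S,8S,8aR)‑3,8‑dihydroxy‑6,8a‑dimethyl‑3‑(propan‑2‑yl)‑1,2,3,3a,4,5,8,8a‑octahydroazulen‑4‑yl 4‑(acetyloxy)benzoate | O[C@H]1C=C(C)C[C@H](OC(=O)c2ccc(OC(C)=O)cc2)[C@@H]2[C@@]1(C)CC[C@@]2(O)C(C)C | intermediate
20 | (2E)‑2‑methylbut‑2‑enoyl chloride | C/C=C(\C)C(Cl)=O | starting material
21 | (3R,3aS,4S,8S,8aR)‑4‑{[4‑(acetyloxy)benzoyl]oxy}‑3‑hydroxy‑6,8a‑dimethyl‑3‑(propan‑2‑yl)‑1,2,3,3a,4,5,8,8a‑octahydroazulen‑8‑yl (2E)‑2‑methylbut‑2‑enoate | C/C=C(\C)C(=O)O[C@H]1C=C(C)C[C@H](OC(=O)c2ccc(OC(C)=O)cc2)[C@@H]2[C@@]1(C)CC[C@@]2(O)C(C)C | intermediate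
22 | (3R,3aS,4S,8S,8aR)‑3‑hydroxy‑4‑[(4‑hydroxybenzoyl)oxy]‑6,8a‑dimethyl‑3‑(propan‑2‑yl)‑1,2,3,3a,4,5,8,8a‑octahydroazulen‑8‑yl (2E)‑2‑methylbut‑2‑enoate | C/C=C(\C)C(=O)O[C@H]1C=C(C)C[C@H](OC(=O)c2ccc(O)cc2)[C@@H]2[C@@]1(C)CC[C@@]2(O)C(C)C | target

**Step count**
Total: 11 steps (step 3 is a one‑step side branch). Longest linear sequence: 10 steps (1, 2, 4–11).

**Three steps most likely to fail**

Step 4 (the proposed new domino). The hindered nitronate may add slowly, E/Z scrambling of the iminium may erode the ee, and the β‑hydroxy aldehyde may dehydrate. The fallback uses known chemistry only; it sets out from 6 and comes back to the route at 10. Nitromethane is added to 6 with the same (S)‑diphenylprolinol trimethylsilyl ether/PhCO2H system, which is the established nitromethane addition to β,β‑disubstituted enals, to give (3R)‑3,7‑dimethyl‑3‑(nitromethyl)‑6‑oxooctanal F1. Its nitronate is C‑allylated with 2‑methylallyl methyl carbonate under Pd(PPh3)4 (zerovalent palladium; Tsuji–Trost allylation of a nitroalkane) to give 9, which is isolated here. Compound 9 is then closed to 10 in a separate enamine aldol step (the same chiral amine at 40 °C, or pyrrolidine/AcOH). Any epimer at the formyl carbon is recycled by K2CO3/MeOH equilibration, since only the cis isomer can close the seven‑membered ring in step 6.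

Step 7 (Nef reaction and conjugation). The secondary nitro group sits next to a quaternary carbon, and the conjugation of a cycloheptenone is an equilibrium that may stop near 4:1. The fallback sets out from 13 and comes back at 16. The nitro group is reduced to the oxime (3R,3aS,4S,8aR)‑8‑(hydroxyimino)‑6,8a‑dimethyl‑3‑(propan‑2‑yl)‑1,2,3,3a,4,7,8,8a‑octahydroazulene‑3,4‑diol F2 with SnCl2·2H2O, PhSH and Et3N (Bartra reduction). The oxime is cleaved with aqueous NaHSO3 in EtOH, and the crude ketone is conjugated with DBU to give 16; residual 15 is separated and resubmitted.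

Step 9 (facial selectivity at C8). The substrate may prefer hydride attack anti to the angular methyl group, which is mismatched with the catalyst. The fallback sets out from 18 and comes back at 21, bypassing 19. Luche reduction (NaBH4, CeCl3·7H2O, MeOH, −40 °C) is run under substrate control to give the C8 epimer (3R,3aS,4S,8R,8aR)‑3,8‑dihydroxy‑6,8a‑dimethyl‑3‑(propan‑2‑yl)‑1,2,3,3a,4,5,8,8a‑octahydroazulen‑4‑yl 4‑(acetyloxy)benzoate F3. Mitsunobu esterification with (2E)‑2‑methylbut‑2‑enoic acid (PPh3, DIAD, toluene, 0 → 23 °C) then inverts C8 and installs the tiglate in one operation, giving 21.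

**Further compounds**
F1 | step 4 | (3R)‑3,7‑dimethyl‑3‑(nitromethyl)‑6‑oxooctanal | O=CC[C@](C)(C[N+](=O)[O-])CCC(=O)C(C)C
F2 | step 7 | (3R,3aS,4S,8aR)‑8‑(hydroxyimino)‑6,8a‑dimethyl‑3‑(propan‑2‑yl)‑1,2,3,3a,4,7,8,8a‑octahydroazulene‑3,4‑diol | ON=C1CC(C)=C[C@H](O)[C@@H]2[C@@]1(C)CC[C@@]2(O)C(C)C
F3 | step 9 | (3R,3aS,4S,8R,8aR)‑3,8‑dihydroxy‑6,8a‑dimethyl‑3‑(propan‑2‑yl)‑1,2,3,3a,4,5,8,8a‑octahydroazulen‑4‑yl 4‑(acetyloxy)benzoate | O[C@@H]1C=C(C)C[C@H](OC(=O)c2ccc(OC(C)=O)cc2)[C@@H]2[C@@]1(C)CC[C@@]2(O)C(C)C
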